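## Retrosynthetic overview

1. The oxirane is made last, by catalyst-controlled nucleophilic epoxidation of the C3=C4 enone; just before it, diimide removes a C6=C7 alkene.
2. Key step: a one-carbon ring expansion (13 to 14 members) by a semipinacol 1,2-alkenyl shift, which inserts the lactic-acid-derived C8 between C7 and C9 and sets C8.
3. The 13-membered carbinol comes from ring-closing metathesis (C6=C7) after vinyl addition to a C9 ketone made by Negishi acylation (C9–C10).
4. The open chain comes from a B-alkyl Suzuki coupling (C14–C1) of a Sharpless-derived tertiary allylic acetate (C12) with a bromodienone made by alkyne carboalumination and acylation (C2–C3).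
5. Ring order: the carbocycle is closed once as a 13-membered ring, then enlarged to 14 members; the oxirane ring is formed last.

Assumption: pent-1-en-4-yne and 2-bromo-3-methylbut-2-enoic acid are taken as catalogue chemicals, and (S)-lactic acid is used as the crystalline acid.

Locants C1–C15 in the text are those of the target ring: C1 carries the isopropylidene carbon C15, C2 and C9 are the ketones, C3/C4 the oxirane, C8 the secondary methyl centre, C12 the acetoxy centre.

## Route

Step 1
Reactants: 1 but-3-yn-1-ol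
Product: 4 (2E)-3-methylpent-2-ene-1,5-diol, via alkenylalane 2 (not isolated), via lithium aluminate 3 (not isolated)
Conditions: AlMe3 (3 equiv), Cp2ZrCl2 (0.25 equiv), ClCH2CH2Cl, 0 °C to rt; evaporate; n-BuLi (1 equiv), THF–hexane, −78 to 0 °C; (CH2O)n, rt; cold 1 M HCl
Reagents that add atoms: trimethylaluminium, C[Al](C)C; formaldehyde (from paraformaldehyde), C=O
Why: Negishi zirconium-catalysed syn-carboalumination puts methyl on the internal and aluminium on the terminal alkyne carbon, and hydroxymethylation of the aluminate with retention gives the (E)-trisubstituted allylic alcohol.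

Step 2
Reactants: 4 (2E)-3-methylpent-2-ene-1,5-diol
Product: 5 [(2S,3S)-3-(2-hydroxyethyl)-3-methyloxiran-2-yl]methanol
Conditions: Ti(OiPr)4 (0.2 equiv), L-(+)-diethyl tartrate (0.24 equiv), t-BuOOH (2 equiv), 4 Å MS, CH2Cl2, −20 °C; non-aqueous work-up
Reagents that add atoms: tert-butyl hydroperoxide, CC(C)(C)OO
Why: Sharpless asymmetric epoxidation of the (E)-allylic alcohol with L-(+)-tartrate gives the (2S,3S)-epoxide, whose quaternary carbon becomes C12 of the target, while the remote hydroxyl does not direct.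

Step 3
Reactants: 5 [(2S,3S)-3-(2-hydroxyethyl)-3-methyloxiran-2-yl]methanol
Product: 6 (2R,3S)-3-(2-iodoethyl)-2-(iodomethyl)-3-methyloxirane
Conditions: I2 (2.6 equiv), PPh3 (2.6 equiv), imidazole (5 equiv), Et2O–MeCN 3:1, 0 °C to rt
Reagents that add atoms: iodine, [I][I]
Why: Garegg–Samuelsson (Appel-type) iodination converts both primary hydroxyls under buffered conditions that leave the oxirane and both stereocentres untouched.

Step 4
Reactants: 6 (2R,3S)-3-(2-iodoethyl)-2-(iodomethyl)-3-methyloxirane
Product: 7 (3S)-5-iodo-3-methylpent-1-en-3-ol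
Conditions: Zn (3 equiv), AcOH (2 equiv), MeOH, 0 °C to rt
Reagents that add atoms: none
Why: Reductive opening of the 2,3-epoxy iodide (zinc insertion next to the oxirane, then β-elimination) transposes the oxygen to the tertiary carbon without touching that stereocentre, and the unactivated primary iodide is inert under these mild conditions.

Step 5
Reactants: 7 (3S)-5-iodo-3-methylpent-1-en-3-ol
Product: 9 (3S)-5-iodo-3-methylpent-1-en-3-yl acetate, via lithium alkoxide 8 (not isolated)
Conditions: LiN(SiMe3)2 (1.05 equiv), THF, −78 °C; Ac2O (1.5 equiv), −78 to 0 °C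
Reagents that add atoms: acetic anhydride, CC(=O)OC(C)=O
Why: O-acylation of the preformed tertiary alkoxide is fast at low temperature, avoids acid (allylic ionisation) and nucleophilic amine catalysts (alkylation by the iodide), and does not touch the stereocentre.

Step 6
Reactants: 10 pent-1-en-4-yne; 11 2-bromo-3-methylbut-2-enoic acid
Product: 14 (5E)-3-bromo-2,6-dimethylnona-2,5,8-trien-4-one, via acid chloride 12 (not isolated), via alkenylalane 13 (not isolated)
Conditions: (a) 11, (COCl)2, DMF (cat.), CH2Cl2, 0 °C to rt, evaporate; (b) 10, AlMe3 (2 equiv), Cp2ZrCl2 (0.2 equiv), CH2Cl2, 0 °C to rt, evaporate excess AlMe3; (c) alane added slowly to the acid chloride, Pd(PPh3)4 (5 mol%), THF, 0 °C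
Reagents that add atoms: trimethylaluminium, C[Al](C)C
Why: Negishi carboalumination fixes the (E)-trisubstituted alkene and palladium-catalysed acylation of the alkenylalane proceeds with retention, the acyl chloride reacting with zerovalent palladium much faster than the hindered vinyl bromide.

Step 7
Reactants: 9 (3S)-5-iodo-3-methylpent-1-en-3-yl acetate; 14 (5E)-3-bromo-2,6-dimethylnona-2,5,8-trien-4-one
Product: 16 (3R,8E)-1-iodo-3,9-dimethyl-7-oxo-6-(propan-2-ylidene)dodeca-8,11-dien-3-yl acetate, via alkylborane 15 (not isolated)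
Conditions: 9, 9-BBN-H (1.1 equiv), THF, 0 °C to rt; then 14, PdCl2(dppf) (5 mol%), AsPh3 (10 mol%), K3PO4 (3 M aq.), DMF, rt
Reagents that add atoms: none
Why: Anti-Markovnikov hydroboration of the vinyl group followed by B-alkyl Suzuki–Miyaura coupling with the α-bromo enone joins C14 to C1; after hydroboration the acetate is no longer allylic, and the primary iodide is far slower in oxidative addition than the α-bromo enone.

Step 8
Reactants: 17 (2S)-2-hydroxypropanoic acid
Product: 19 (2S)-2-[(trimethylsilyl)oxy]propanoyl chloride, via bis-silyl lactate 18 (not isolated)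
Conditions: HN(SiMe3)2 (1.1 equiv), Me3SiCl (cat.), 60 °C, evaporate; (COCl)2 (1.05 equiv), DMF (cat.), CH2Cl2, 0 °C to rt; distil
Reagents that add atoms: hexamethyldisilazane, C[Si](C)(C)N[Si](C)(C)C; oxalyl chloride, O=C(Cl)C(Cl)=O
Why: Exhaustive silylation followed by the neutral conversion of a silyl ester into the acid chloride with oxalyl chloride and DMF keeps the silyl ether and the lactate stereocentre intact.

Step 9
Reactants: 16 (3R,8E)-1-iodo-3,9-dimethyl-7-oxo-6-(propan-2-ylidene)dodeca-8,11-dien-3-yl acetate; 19 (2S)-2-[(trimethylsilyl)oxy]propanoyl chloride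
Product: 21 (2S,6R,11E)-6,12-dimethyl-3,10-dioxo-9-(propan-2-ylidene)-2-[(trimethylsilyl)oxy]pentadeca-11,14-dien-6-yl acetate, via alkylzinc iodide 20 (not isolated)
Conditions: 16, Zn (activated with BrCH2CH2Br and Me3SiCl), THF, 40 °C; then 19, Pd(PPh3)4 (5 mol%), THF, 0 °C to rt
Reagents that add atoms: none
Why: Zinc insertion into the primary iodide gives an alkylzinc that tolerates acetate and enone, and Negishi acylation forms the C9–C10 bond and the C9 ketone without base, so the lactate-derived C8 centre does not epimerise.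

Step 10
Reactants: 21 (2S,6R,11E)-6,12-dimethyl-3,10-dioxo-9-(propan-2-ylidene)-2-[(trimethylsilyl)oxy]pentadeca-11,14-dien-6-yl acetate
Product: 23 (2S,6R,11E)-3-ethenyl-2,3-dihydroxy-6,12-dimethyl-10-oxo-9-(propan-2-ylidene)pentadeca-11,14-dien-6-yl acetate, via magnesium alkoxide 22 (not isolated)
Conditions: CH2=CHMgBr (1.2 equiv), THF, −78 °C; AcOH at −78 °C, then AcOH–THF–H2O 3:1:1, rt
Reagents that add atoms: vinylmagnesium bromide, C=C[Mg]Br
Why: At −78 °C the Grignard reagent adds to the unhindered, α-oxygen-activated C9 ketone in preference to the doubly β,β-disubstituted dienone and the tertiary acetate, and mild acid removes the silyl ether; the new carbinol centre (both epimers) is erased in step 13.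

Step 11
Reactants: 23 (2S,6R,11E)-3-ethenyl-2,3-dihydroxy-6,12-dimethyl-10-oxo-9-(propan-2-ylidene)pentadeca-11,14-dien-6-yl acetate
Product: 24 (2S,6R,11E)-6-acetoxy-3-ethenyl-3-hydroxy-6,12-dimethyl-10-oxo-9-(propan-2-ylidene)pentadeca-11,14-dien-2-yl methanesulfonate
Conditions: MsCl (1.2 equiv), Et3N (2 equiv), CH2Cl2, −20 °C
Reagents that add atoms: methanesulfonyl chloride, CS(=O)(=O)Cl
Why: Sulfonylation is selective for the secondary over the hindered tertiary hydroxyl and does not break the C8–O bond, so C8 stays (S).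

Step 12
Reactants: 24 (2S,6R,11E)-6-acetoxy-3-ethenyl-3-hydroxy-6,12-dimethyl-10-oxo-9-(propan-2-ylidene)pentadeca-11,14-dien-2-yl methanesulfonate
Product: 25 (1S)-1-[(4R,9E)-4-acetoxy-1-hydroxy-4,10-dimethyl-8-oxo-7-(propan-2-ylidene)cyclotrideca-9,12-dien-1-yl]ethyl methanesulfonate
Conditions: second-generation Grubbs catalyst, RuCl2(=CHPh)(H2IMes)(PCy3) (10 mol%), 1,4-benzoquinone (20 mol%), CH2Cl2 (1 mM), 40 °C
Reagents that add atoms: none
Why: Ring-closing metathesis engages only the two monosubstituted alkenes (the tri- and tetrasubstituted enone alkenes are inert), closing the 13-membered ring at C6=C7 and turning the vinyl group on the carbinol carbon into an endocyclic alkenyl group; the alkene geometry is irrelevant.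

Step 13
Reactants: 25 (1S)-1-[(4R,9E)-4-acetoxy-1-hydroxy-4,10-dimethyl-8-oxo-7-(propan-2-ylidene)cyclotrideca-9,12-dien-1-yl]ethyl methanesulfonate
Product: 27 (3E,8S,12R)-4,8,12-trimethyl-2,9-dioxo-1-(propan-2-ylidene)cyclotetradeca-3,6-dien-12-yl acetate, via aluminium alkoxide 26 (not isolated)
Conditions: AlEt3 (3 equiv), CH2Cl2, −78 to −40 °C; cold 1 M HCl
Reagents that add atoms: none
Why: Proposed new method: an organoaluminium-triggered semipinacol ring expansion of a macrocyclic tertiary allylic carbinol, in which AlEt3 turns the C9 hydroxyl into an aluminium alkoxide and, as a Lewis acid, loosens the exocyclic C8–OMs bond, so that the endocyclic alkenyl carbon C7 (the better migrating group, by π-participation) shifts from C9 to C8 anti to the departing mesylate while C9–O becomes the carbonyl; C8 thereby enters the ring (13 to 14 members) with inversion, which converts the (S)-mesylate into the (8S)-methyl ketone, and both carbinol epimers and both C6=C7 isomers converge; the closest known reaction types are the Suzuki–Tsuchihashi pinacol-type 1,2-alkenyl shift of open-chain β-mesyloxy tertiary alcohols and the Tiffeneau–Demjanov/Sisti-type ring enlargement of 1-(1-haloalkyl)cycloalkanols, neither shown for an endocyclic alkenyl migration in a macrocycle.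

Step 14
Reactants: 27 (3E,8S,12R)-4,8,12-trimethyl-2,9-dioxo-1-(propan-2-ylidene)cyclotetradeca-3,6-dien-12-yl acetate
Product: 28 (3E,8S,12R)-4,8,12-trimethyl-2,9-dioxo-1-(propan-2-ylidene)cyclotetradec-3-en-12-yl acetate
Conditions: KO2CN=NCO2K (10 equiv), AcOH (20 equiv), MeOH–CH2Cl2, 0 °C to rt
Reagents that add atoms: none
Why: Diimide reduction saturates the isolated disubstituted C6=C7 alkene far faster than the polarised tri- and tetrasubstituted enone alkenes and, being free of base and metal, neither conjugates the β,γ-enone nor epimerises C8.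

Step 15
Reactants: 28 (3E,8S,12R)-4,8,12-trimethyl-2,9-dioxo-1-(propan-2-ylidene)cyclotetradec-3-en-12-yl acetate
Product: 29 (3R,4S,8S,12R)-3,4-epoxy-4,8,12-trimethyl-2,9-dioxo-1-(propan-2-ylidene)cyclotetradecan-12-yl acetate
Conditions: La(OiPr)3 (10 mol%), (S)-BINOL (10 mol%), Ph3As=O (10 mol%), t-BuOOH (1.5 equiv), 4 Å MS, THF, rt
Reagents that add atoms: tert-butyl hydroperoxide, CC(C)(C)OO
Why: Lanthanum–BINOL-catalysed Weitz–Scheffer epoxidation attacks only the (E)-C3=C4 enone (the twisted, tetrasubstituted C1=C15 enone is too hindered), gives the trans-oxirane from the (E)-alkene, and the ligand fixes the face for (3R,4S); (S)-BINOL is assigned by analogy with simple (E)-enones and must be confirmed on 28.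

## Compound list

1 | but-3-yn-1-ol | C#CCCO | starting material
2 | {[(3E)-4-(dimethylalumanyl)-3-methylbut-3-en-1-yl]oxy}(dimethyl)alumane | C[Al](C)/C=C(\C)CCO[Al](C)C | intermediate
3 | lithium butyl{(1E)-4-[(dimethylalumanyl)oxy]-2-methylbut-1-en-1-yl}dimethylaluminate | [Li+].CCCC[Al-](C)(C)/C=C(\C)CCO[Al](C)C | intermediate
4 | (2E)-3-methylpent-2-ene-1,5-diol | OC/C=C(\C)CCO | intermediate
5 | [(2S,3S)-3-(2-hydroxyethyl)-3-methyloxiran-2-yl]methanol | OC[C@@H]1O[C@@]1(C)CCO | intermediate
6 | (2R,3S)-3-(2-iodoethyl)-2-(iodomethyl)-3-methyloxirane | IC[C@@H]1O[C@@]1(C)CCI | intermediate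
7 | (3S)-5-iodo-3-methylpent-1-en-3-ol | C=C[C@@](C)(O)CCI | intermediate
8 | lithium (3S)-5-iodo-3-methylpent-1-en-3-olate | C=C[C@@](C)([O-])CCI.[Li+] | intermediate
9 | (3S)-5-iodo-3-methylpent-1-en-3-yl acetate | C=C[C@@](C)(OC(C)=O)CCI | intermediate
10 | pent-1-en-4-yne | C=CCC#C | starting material
11 | 2-bromo-3-methylbut-2-enoic acid | CC(C)=C(Br)C(O)=O | starting material
12 | 2-bromo-3-methylbut-2-enoyl chloride | CC(C)=C(Br)C(Cl)=O | intermediate
13 | dimethyl[(1E)-2-methylpenta-1,4-dien-1-yl]alumane | C[Al](C)/C=C(\C)CC=C | intermediate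
14 | (5E)-3-bromo-2,6-dimethylnona-2,5,8-trien-4-one | CC(C)=C(Br)C(=O)/C=C(\C)CC=C | intermediate
15 | (3R)-1-(9-borabicyclo[3.3.1]nonan-9-yl)-5-iodo-3-methylpentan-3-yl acetate | ICC[C@](C)(OC(C)=O)CCB1C2CCCC1CCC2 | intermediate
16 | (3R,8E)-1-iodo-3,9-dimethyl-7-oxo-6-(propan-2-ylidene)dodeca-8,11-dien-3-yl acetate | ICC[C@](C)(OC(C)=O)CCC(=C(C)C)C(=O)/C=C(\C)CC=C | intermediate
17 | (2S)-2-hydroxypropanoic acid, (S)-lactic acid | C[C@H](O)C(O)=O | starting material
18 | trimethylsilyl (2S)-2-[(trimethylsilyl)oxy]propanoate | C[C@H](O[Si](C)(C)C)C(=O)O[Si](C)(C)C | intermediate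
19 | (2S)-2-[(trimethylsilyl)oxy]propanoyl chloride | C[C@H](O[Si](C)(C)C)C(Cl)=O | intermediate
20 | [(3R,8E)-3-acetoxy-3,9-dimethyl-7-oxo-6-(propan-2-ylidene)dodeca-8,11-dien-1-yl](iodo)zinc | I[Zn]CC[C@](C)(OC(C)=O)CCC(=C(C)C)C(=O)/C=C(\C)CC=C | intermediate
21 | (2S,6R,11E)-6,12-dimethyl-3,10-dioxo-9-(propan-2-ylidene)-2-[(trimethylsilyl)oxy]pentadeca-11,14-dien-6-yl acetate | C[C@H](O[Si](C)(C)C)C(=O)CC[C@](C)(OC(C)=O)CCC(=C(C)C)C(=O)/C=C(\C)CC=C | intermediate
22 | bromomagnesium (2S,6R,11E)-6-acetoxy-3-ethenyl-6,12-dimethyl-10-oxo-9-(propan-2-ylidene)-2-[(trimethylsilyl)oxy]pentadeca-11,14-dien-3-olate (both C3 epimers) | C[C@H](O[Si](C)(C)C)C(O[Mg]Br)(C=C)CC[C@](C)(OC(C)=O)CCC(=C(C)C)C(=O)/C=C(\C)CC=C | intermediate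
23 | (2S,6R,11E)-3-ethenyl-2,3-dihydroxy-6,12-dimethyl-10-oxo-9-(propan-2-ylidene)pentadeca-11,14-dien-6-yl acetate (both C3 epimers) | C[C@H](O)C(O)(C=C)CC[C@](C)(OC(C)=O)CCC(=C(C)C)C(=O)/C=C(\C)CC=C | intermediate
24 | (2S,6R,11E)-6-acetoxy-3-ethenyl-3-hydroxy-6,12-dimethyl-10-oxo-9-(propan-2-ylidene)pentadeca-11,14-dien-2-yl methanesulfonate (both C3 epimers) | C[C@H](OS(C)(=O)=O)C(O)(C=C)CC[C@](C)(OC(C)=O)CCC(=C(C)C)C(=O)/C=C(\C)CC=C | intermediate
25 | (1S)-1-[(4R,9E)-4-acetoxy-1-hydroxy-4,10-dimethyl-8-oxo-7-(propan-2-ylidene)cyclotrideca-9,12-dien-1-yl]ethyl methanesulfonate (13-membered ring made of C9 to C14 and C1 to C7; both carbinol epimers; C6=C7 E/Z mixture) | CC(=O)O[C@@]1(C)CCC(O)([C@H](C)OS(C)(=O)=O)C=CC/C(C)=C/C(=O)C(=C(C)C)CC1 | intermediate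
26 | diethylaluminium alkoxide of 25 | CC(=O)O[C@@]1(C)CCC(O[Al](CC)CC)([C@H](C)OS(C)(=O)=O)C=CC/C(C)=C/C(=O)C(=C(C)C)CC1 | intermediate
27 | (3E,8S,12R)-4,8,12-trimethyl-2,9-dioxo-1-(propan-2-ylidene)cyclotetradeca-3,6-dien-12-yl acetate (C6=C7 E/Z mixture) | CC(=O)O[C@@]1(C)CCC(=O)[C@@H](C)C=CC/C(C)=C/C(=O)C(=C(C)C)CC1 | intermediate
28 | (3E,8S,12R)-4,8,12-trimethyl-2,9-dioxo-1-(propan-2-ylidene)cyclotetradec-3-en-12-yl acetate | CC(=O)O[C@@]1(C)CCC(=O)[C@@H](C)CCC/C(C)=C/C(=O)C(=C(C)C)CC1 | intermediate
29 | (3R,4S,8S,12R)-3,4-epoxy-4,8,12-trimethyl-2,9-dioxo-1-(propan-2-ylidene)cyclotetradecan-12-yl acetate, CNP0229580.1 | CC(=O)O[C@@]1(C)CCC(=O)[C@@H](C)CCC[C@]2(C)O[C@H]2C(=O)C(=C(C)C)CC1 | target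

## Step count and risks

Total step count: 15. Longest linear sequence: 13 (steps 1 to 5, 7, 9 to 15).

The three steps most likely to fail:

Step 7, the B-alkyl Suzuki–Miyaura coupling. The bromide of 14 sits on a tetrasubstituted alkene, and the 1,4-diene of 14 can slip into conjugation in aqueous base. The fallback changes the order of bond formation; it sets out from 9 and comes back at 16. Borane 15, made from 9 as before, is coupled with the potassium salt of bromo acid 11 (same palladium system, one more equivalent of K3PO4) to give (5R)-5-acetoxy-7-iodo-5-methyl-2-(propan-2-ylidene)heptanoic acid F1. Oxalyl chloride with catalytic DMF converts it into (5R)-5-acetoxy-7-iodo-5-methyl-2-(propan-2-ylidene)heptanoyl chloride F2. Pd(PPh3)4-catalysed acylation of alkenylalane 13 with F2 then gives 16, so the diene never meets aqueous base.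

Step 13, the proposed new ring expansion. The ring alkyl carbon C10 could migrate instead of C7, or the macrocycle could hold the C9–C7 bond away from the anti alignment with the mesylate. The fallback uses known chemistry and runs the 1,2-shift before the ring closure; it sets out from 24 and comes back at 27. Open-chain 24 is treated with AlEt3 (CH2Cl2, −78 °C), the established Suzuki–Tsuchihashi 1,2-vinyl shift of an acyclic β-mesyloxy tertiary alcohol with inversion. This gives (3S,7R,12E)-3,7,13-trimethyl-4,11-dioxo-10-(propan-2-ylidene)hexadeca-1,12,15-trien-7-yl acetate F3. Ring-closing metathesis of F3 (second-generation Grubbs catalyst, RuCl2(=CHPh)(H2IMes)(PCy3), 1,4-benzoquinone, CH2Cl2, 1 mM, 40 °C) closes the 14-membered ring directly to 27.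

Step 15, the final epoxidation. The face selectivity on a β,β-disubstituted macrocyclic enone is not secured by precedent, and the lanthanum alkoxide could epimerise C8. The fallback replaces nucleophilic epoxidation of the enone by hydroxyl-directed, tartrate-controlled epoxidation; it sets out from 28 and comes back at 29. NaBH4 with CeCl3·7H2O (MeOH, −40 °C) reduces both ketones to (3E,8S,12R)-2,9-dihydroxy-4,8,12-trimethyl-1-(propan-2-ylidene)cyclotetradec-3-en-12-yl acetate F4, as a mixture of epimers at C2 and C9. Sharpless epoxidation (Ti(OiPr)4, L-(+)-diisopropyl tartrate, t-BuOOH, CH2Cl2, −20 °C), run as a kinetic resolution of the C2 epimers, gives (3S,4S,8S,12R)-3,4-epoxy-2,9-dihydroxy-4,8,12-trimethyl-1-(propan-2-ylidene)cyclotetradecan-12-yl acetate F5. The oxirane has the sense of the target, by the same tartrate-to-face relation as in step 2. The slow C2 epimer is re-oxidised to 28 and recycled, so at most half of the material is converted per pass. Dess–Martin periodinane (CH2Cl2, NaHCO3) oxidises both carbinols of F5 to 29.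

Further compounds

F1 | step 7 | (5R)-5-acetoxy-7-iodo-5-methyl-2-(propan-2-ylidene)heptanoic acid | ICC[C@](C)(OC(C)=O)CCC(=C(C)C)C(O)=O
F2 | step 7 | (5R)-5-acetoxy-7-iodo-5-methyl-2-(propan-2-ylidene)heptanoyl chloride | ICC[C@](C)(OC(C)=O)CCC(=C(C)C)C(Cl)=O
F3 | step 13 | (3S,7R,12E)-3,7,13-trimethyl-4,11-dioxo-10-(propan-2-ylidene)hexadeca-1,12,15-trien-7-yl acetate | C=C[C@H](C)C(=O)CC[C@](C)(OC(C)=O)CCC(=C(C)C)C(=O)/C=C(\C)CC=C
F4 | step 15 | (3E,8S,12R)-2,9-dihydroxy-4,8,12-trimethyl-1-(propan-2-ylidene)cyclotetradec-3-en-12-yl acetate (epimers at C2 and C9) | CC(=O)O[C@@]1(C)CCC(O)[C@@H](C)CCC/C(C)=C/C(O)C(=C(C)C)CC1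
F5 | step 15 | (3S,4S,8S,12R)-3,4-epoxy-2,9-dihydroxy-4,8,12-trimethyl-1-(propan-2-ylidene)cyclotetradecan-12-yl acetate (fast-reacting C2 epimer; C9 epimers) | CC(=O)O[C@@]1(C)CCC(O)[C@@H](C)CCC[C@]2(C)O[C@H]2C(O)C(=C(C)C)CC1
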